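Moles per litre were the unit I reduced the readings to, since the asked average is monomer in chains over chains begun, and the readings show the first of these but not the second.

the same everywhere: initiator 35 mM; stray impurity 50 mM

|  | free monomer | protic impurity | remark | time |
|---|---|---|---|---|
| spring | 0.99 M | 0.0355 M | run made earlier |  |
| dusk | 1.6 M | 0.0355 M | run made earlier |  |
| dawn | 0.71 M | 0.053 M | run made earlier |  |
| flask | 0.71 M | 0.0355 M |  | 10 h |

| run | time / h | monomer in chains / % | free monomer / % |
|---|---|---|---|
| spring | 1.33 | 3.4 | 90.6 |
| spring | 4.00 | 9.1 | 79.8 |
| spring | 6.00 | 11.5 | 72.1 |
| spring | 10.0 | 15.2 | 61.8 |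
| dusk | 0.833 | 2.1 | 92.2 |
| dusk | 2.00 | 8.4 | 83.6 |
| dusk | 4.00 | 17.2 | 73.1 |
| dusk | 10.0 | 30.8 | 49.6 |
| dawn | 2.50 | 4.4 | 83.5 |
| dawn | 5.00 | 5.9 | 76.6 |
| dawn | 8.00 | 5.7 | 68.7 |
| dawn | 10.0 | 9.0 | 65.0 |

(scatter of a reading: 1 percentage point)

- average number of monomer units in a chain (chains begun, living or dead) at 10 h
- part of the free monomer that has reacted at 10 h

- the average divides the monomer in chains by the number of chains begun, living and dead together
- the earlier runs do not show the number of chains; that part of a forecast is a guess

The dawn run had the flask's free monomer charge but more protic impurity, so for c, the part of the free monomer reacted at the asked time, I started from that run and supposed that protic impurity removes free monomer one for one, giving the flask back that difference: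

c ≈ 35.0% − 2.46% = 32.5%

For the flask I took monomer in chains, U, from the dawn reading at 10.0 h, which carries its scatter:

U ≈ 0.0639 M

If every initiator began a chain, the average chain length dp would be

dp ≈ U / initiator = 1.83

That denominator was the weak link, because the stray impurity charge is larger than the initiator charge. I therefore supposed that stray impurity destroys initiator, which makes initiator, the smaller charge, the limiting reagent, and reckoned the spare initiator S, the initiator charge minus the stray impurity charge:

S = −15.0 mM

With S below zero, I supposed that the chains begun came from initiator that free monomer reached before stray impurity did. The earlier runs do not show the number of these chains, so I committed to 32.5% for c and to a dp above 1.83 by an unknown factor.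

The forecast gave 3 for dp and 36% for c, and said of the first: “This part is a guess, since transfer could add chains.”

The flask gave 60.5 for dp and 33.9% for c.

    monomer in chains + living end → free monomer + living end, rate k1*[living end] as long as [monomer in chains] is above zero (k = 0.160 min⁻¹)
    free monomer → uncatalysed product (k = 4.20 × 10⁻⁴ min⁻¹)
    initiator + stray impurity → spent initiator (k = 59.0 M⁻¹ min⁻¹)
    free monomer + living end → monomer in chains + living end, rate k4*[living end]*[free monomer] (k = 0.460 M⁻¹ min⁻¹)
    free monomer + initiator → living end + monomer in chains (k = 0.0770 M⁻¹ min⁻¹)
    protic impurity + free monomer → quenched substrate (k = 0.320 M⁻¹ min⁻¹)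

At the start of the flask, stray impurity took initiator at 2.95 min⁻¹ and free monomer took it at 0.0547 min⁻¹, which is 54.0 times slower. At 10.0 h the flask held 0.0340 M of spent initiator against 0.00104 M of living end, and its stray impurity stood at 16.0 mM, the shortfall of 15.0 mM plus those living ends. The neighbour flask charged with 0.088 M of initiator has S = 0.0380 M; it held 0.0380 M of living end, and its dp was 6.32.

(Readings and results stem from a simulated flask for substances that don't exist, noise included.)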